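**Plan**
- Numbering: C1 = quaternary carbon with the angular methyl, C2/C3 = ring A methylenes, C4 = C(OH)(iPr), C5 = ring-fusion CH, C6 = CH–O-acyl, C7 = CH2, C8(Me)=C9, C10 = CH2. Ring A = C1–C5, ring B = C1, C5–C10; β = the face of the C1 methyl and the C4 oxygen.
- Retrosynthesis: cut the C6–O ester bond; trade C9–H for a C9 carbonyl (through the C8=C9 enol triflate) and the C5–H/C6–OH pair for a C5=C6 alkene; then cut C1–C10 by a retro-Claisen step that re-joins C6 to the C9 oxygen.
- Enabling feature: C6 and C9 lie 1,4 across ring B, so an oxygen bridge between them gives a five-membered 2-methylideneoxolane (O, C9, C8, C7, C6) hung through C6 on the ring A alkene C5=C1. The chain C10=C9–O–C6–C5=C1 is an allyl vinyl ether whose [3,3] shift makes the quaternary C1–C10 bond and ring B in one event.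
- Forward order: ring A first (ozonolysis/aldol ring contraction of (S)-terpinen-4-ol), then the oxolane on the ring A aldehyde, then ring B by Claisen ring expansion, then C9 deoxygenation, C5/C6 functionalisation and esterification.
- Stereochemistry: C4 from the chiral pool; C6 of the lactone by catalyst control, relayed to C1 in the [3,3] shift; C5 and C6 by α-face hydroboration; the C8 epimers converge at the enol triflate.

Key step: step 7

Assumption: (S)-(+)-terpinen-4-ol is taken as a single enantiomer (material of lower purity would be enriched first). Compounds 11, 12 and 13 are carried as epimer mixtures at C8, and their SMILES leave that centre open.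

**Step 1**
Reactants: 1 (S)-terpinen-4-ol
Product: 2 triethyl{[(1S)-4-methyl-1-(propan-2-yl)cyclohex-3-en-1-yl]oxy}silane
Conditions: TESOTf, 2,6-lutidine, CH2Cl2, 0 °C → rt
Reagents that add atoms: triethylsilyl trifluoromethanesulfonate, CC[Si](CC)(CC)OS(=O)(=O)C(F)(F)F
Why: Silyl triflate silylation of a hindered tertiary alcohol is reliable, touches no stereocentre, and the ether protects the carbinol from retro-aldol cleavage in steps 2–3 and later shields the β face.

**Step 2**
Reactants: 2 TES ether of terpinen-4-ol
Product: 4 (3S)-6-oxo-3-(propan-2-yl)-3-(triethylsilyloxy)heptanal, via ozonide 3 (not isolated)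
Conditions: O3, CH2Cl2, −78 °C; then PPh3, −78 °C → rt
Reagents that add atoms: ozone, [O-][O+]=O
Why: Ozonolysis of the only alkene followed by reductive cleavage of the ozonide should give the methyl ketone and the aldehyde without affecting the quaternary C4 centre or the silyl ether.

**Step 3**
Reactants: 4 keto aldehyde
Product: 6 (5R)-2-methyl-5-(propan-2-yl)-5-(triethylsilyloxy)cyclopent-1-ene-1-carbaldehyde, via aldol adduct 5 (not isolated)
Conditions: piperidine (cat.), AcOH (cat.), toluene, 4 Å MS, 60 °C
Reagents that add atoms: none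
Why: In this amine–acid catalysed intramolecular aldol condensation the aldehyde enamine adds to the methyl ketone to close ring A and water is lost to the conjugated enal, the formyl-cyclopentene being the usual outcome under enamine catalysis and the tertiary silanolate being a reluctant leaving group under these mild conditions.

**Step 4**
Reactants: 6 ring A enal; 7 ethyl 2-(bromomethyl)acrylate
Product: 10 (5S)-3-methylidene-5-[(5R)-2-methyl-5-(propan-2-yl)-5-(triethylsilyloxy)cyclopent-1-en-1-yl]oxolan-2-one, via TMS ether 8 (not isolated), via hydroxy ester 9 (not isolated)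
Conditions: CrCl2 (10 mol %), chiral 3,6-di-tert-butyl-1,8-bis(4-isopropyl-4,5-dihydrooxazol-2-yl)carbazole ligand (12 mol %, antipode that directs Si-face addition), iPr2NEt, Mn, TMSCl, THF, rt; then TBAF, THF, 0 °C
Reagents that add atoms: none
Why: In this catalytic asymmetric Nozaki–Hiyama–Kishi 2-(alkoxycarbonyl)allylation the allyl species bound to the chiral trivalent chromium complex adds 1,2 to the enal on its Si face to set C6 as S, and fluoride cleavage of the secondary TMS ether frees the alkoxide that closes the lactone on the ethyl ester while the tertiary TES ether is left alone.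

**Step 5**
Reactants: 10 α-methylene lactone
Product: 11 (5S)-3-methyl-5-[(5R)-2-methyl-5-(propan-2-yl)-5-(triethylsilyloxy)cyclopent-1-en-1-yl]oxolan-2-one (epimers at C3 of the lactone, which is C8)
Conditions: H2 (1 atm), RhCl(PPh3)3 (5 mol %), benzene–EtOH, rt
Reagents that add atoms: none
Why: Homogeneous hydrogenation should saturate the unhindered 1,1-disubstituted exocyclic alkene and leave the tetrasubstituted ring alkene and the allylic C–O bond alone, and the uncontrolled new C8 centre is of no consequence because it becomes sp2 again in step 8.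

**Step 6**
Reactants: 11 α-methyl lactone
Product: 12 (5S)-3-methyl-2-methylidene-5-[(5R)-2-methyl-5-(propan-2-yl)-5-(triethylsilyloxy)cyclopent-1-en-1-yl]oxolane
Conditions: Cp2TiMe2, toluene, 70 °C, dark; filtration through basic Al2O3
Reagents that add atoms: dimethyltitanocene Cp2TiMe2, C[Ti](C)(C1C=CC=C1)C1C=CC=C1
Why: Carbonyl methylenation with Cp2TiMe2 (Petasis olefination) proceeds by [2+2] addition of thermally formed Cp2Ti=CH2 to the lactone carbonyl and cycloreversion, giving the exocyclic enol ether under non-acidic conditions that leave C6 untouched.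

**Step 7**
Reactants: 12 2-methylidene-5-(cyclopentenyl)oxolane
Product: 13 (1R,4R)-4-(triethylsilyloxy)dauc-5-en-9-one (C8 epimers)
Conditions: degassed xylenes, iPr2NEt (trace), base-washed sealed tube, 180 °C
Reagents that add atoms: none
Why: The allyl vinyl ether C10=C9–O–C6–C5=C1 undergoes a concerted suprafacial [3,3]-sigmatropic (Claisen) shift in which C10 bonds to C1, the C6–O bond breaks, C9 becomes the carbonyl carbon and the C5=C6 alkene appears. The closest known reaction is the thermal Claisen ring expansion of 2-methylidene-5-vinyloxolanes (methylenated γ-lactones) to cyclohept-4-enones. Ring B closes as a two-carbon ring expansion: the C7–C8 bridge of the oxolane spans a boat-like six-centre transition state, so the five-membered oxacycle becomes the seven-membered carbocycle with a cis C5=C6 bond, the only geometry the tether allows. The new quaternary centre C1 is controlled by C6, because only the conformer with C7 turned toward C1 can close, which forces C10 onto the face of C1 that carries the C6–O bond (the α face for 6S) and leaves the methyl β (1R); both C8 epimers give the same C1 configuration. The step needs the [3,3] shift to outrun acid-catalysed migration of the exocyclic enol ether double bond into the ring and ionisation of the allylic C6–O bond, which is secured by base-washed glassware, the amine additive and a non-polar solvent. The tetrasubstituted C1 terminus gives the quaternary centre directly, and the tertiary TES ether is a spectator.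

**Step 8**
Reactants: 13 cycloheptenone
Product: 15 (1R,4R)-4-(triethylsilyloxy)dauca-5,8-dien-9-yl trifluoromethanesulfonate, via bromomagnesium enolate 14 (not isolated)
Conditions: iPr2NMgBr (from EtMgBr, iPr2NH), Et2O, rt; then PhNTf2, THF, rt → 40 °C
Reagents that add atoms: N-phenylbis(trifluoromethanesulfonimide), O=S(=O)(N(c1ccccc1)S(=O)(=O)C(F)(F)F)C(F)(F)F
Why: Enol triflate formation through a thermodynamic enolate should work because the equilibrating bromomagnesium enolate settles on the more substituted C8=C9 isomer and O-triflation with PhNTf2 fixes it, which also removes the C8 stereocentre.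

**Step 9**
Reactants: 15 dienyl triflate
Product: 17 (1R,4R,5S,6S)-6-hydroxy-4-(triethylsilyloxy)dauc-8-en-9-yl trifluoromethanesulfonate, via C6 alkylborane 16 (not isolated)
Conditions: BH3·THF, THF, 0 °C → rt; then NaBO3·4H2O, THF–H2O, rt
Reagents that add atoms: sodium perborate tetrahydrate NaBO3·4H2O (peroxoborate dimer, water of crystallisation omitted), [Na+].[Na+].O[B-]1(O)OO[B-](O)(O)OO1
Why: Hydroboration–oxidation should hit the electron-rich trisubstituted C5=C6 alkene in preference to the electron-poor tetrasubstituted enol triflate, with boron at the less substituted C6 and syn delivery of H to C5 on the α face away from the angular methyl and the silyloxy group (the pattern of steroidal 5-enes), and near-neutral perborate oxidation with retention then gives the trans-fused 5α-H, 6α-OH array without harming the triflate.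

**Step 10**
Reactants: 17 hydroxy triflate
Product: 18 (1R,4R,5S,6S)-4-(triethylsilyloxy)dauc-8-en-6-ol
Conditions: Pd(OAc)2 (5 mol %), PPh3, Bu3N, HCO2H, DMF, 60 °C
Reagents that add atoms: none
Why: In this palladium-catalysed formate reduction of an enol triflate, zerovalent palladium inserts into the C9–OTf bond, formate supplies hydride by decarboxylation and reductive elimination leaves C9–H with the alkene fixed at C8=C9, while the free alcohol, the silyl ether and all stereocentres are untouched.

**Step 11**
Reactants: 19 (E)-p-coumaric acid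
Product: 21 (2E)-3-[4-(tert-butyldimethylsilyloxy)phenyl]prop-2-enoic acid, via bis-silyl derivative 20 (not isolated)
Conditions: TBSCl, imidazole, DMF, rt; then AcOH, THF–H2O, rt
Reagents that add atoms: tert-butyldimethylsilyl chloride, CC(C)(C)[Si](C)(C)Cl
Why: Silylation of both the phenol and the acid followed by selective hydrolysis of the far more labile silyl ester should leave the phenol protected and the E alkene unchanged.

**Step 12**
Reactants: 18 C6 alcohol; 21 protected p-coumaric acid
Product: 22 (1R,4R,5S,6S)-4-(triethylsilyloxy)dauc-8-en-6-yl (2E)-3-[4-(tert-butyldimethylsilyloxy)phenyl]prop-2-enoate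
Conditions: DCC, DMAP, CH2Cl2, 0 °C → rt
Reagents that add atoms: none
Why: Steglich esterification acylates the only free hydroxyl with retention at C6 because the C6–O bond is not broken, and the masked phenol cannot compete.

**Step 13**
Reactants: 22 bis-silyl ester
Product: 23 (1R,4R,5S,6S)-4-hydroxydauc-8-en-6-yl (2E)-3-(4-hydroxyphenyl)prop-2-enoate (target)
Conditions: TBAF, AcOH, THF, 0 °C → rt
Reagents that add atoms: none
Why: Fluoride-mediated desilylation should remove the aryl TBS ether and the tertiary TES ether in one operation, and the acetic acid buffer keeps the medium from promoting acyl migration to the C4 oxygen or ester cleavage.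

**Compound list**
1 | (S)-(+)-terpinen-4-ol, (1S)-4-methyl-1-(propan-2-yl)cyclohex-3-en-1-ol | CC1=CC[C@](O)(C(C)C)CC1 | starting material
2 | triethyl{[(1S)-4-methyl-1-(propan-2-yl)cyclohex-3-en-1-yl]oxy}silane | CC1=CC[C@](O[Si](CC)(CC)CC)(C(C)C)CC1 | intermediate
3 | ozonide of 2, (4S)-1-methyl-4-(propan-2-yl)-4-(triethylsilyloxy)-7,8,9-trioxabicyclo[4.2.1]nonane (mixture at the bridgeheads) | CC12CC[C@@](O[Si](CC)(CC)CC)(C(C)C)CC(OO1)O2 | intermediate (not isolated)
4 | (3S)-6-oxo-3-(propan-2-yl)-3-(triethylsilyloxy)heptanal | CC(=O)CC[C@@](O[Si](CC)(CC)CC)(C(C)C)CC=O | intermediate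
5 | (5R)-2-hydroxy-2-methyl-5-(propan-2-yl)-5-(triethylsilyloxy)cyclopentane-1-carbaldehyde (mixture at C1 and C2) | O=CC1C(C)(O)CC[C@@]1(O[Si](CC)(CC)CC)C(C)C | intermediate (not isolated)
6 | (5R)-2-methyl-5-(propan-2-yl)-5-(triethylsilyloxy)cyclopent-1-ene-1-carbaldehyde | O=CC1=C(C)CC[C@@]1(O[Si](CC)(CC)CC)C(C)C | intermediate
7 | ethyl 2-(bromomethyl)acrylate | C=C(CBr)C(=O)OCC | starting material
8 | ethyl (4S)-2-methylidene-4-[(5R)-2-methyl-5-(propan-2-yl)-5-(triethylsilyloxy)cyclopent-1-en-1-yl]-4-(trimethylsilyloxy)butanoate | CCOC(=O)C(=C)C[C@H](O[Si](C)(C)C)C1=C(C)CC[C@@]1(O[Si](CC)(CC)CC)C(C)C | intermediate (not isolated)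
9 | ethyl (4S)-4-hydroxy-2-methylidene-4-[(5R)-2-methyl-5-(propan-2-yl)-5-(triethylsilyloxy)cyclopent-1-en-1-yl]butanoate | CCOC(=O)C(=C)C[C@H](O)C1=C(C)CC[C@@]1(O[Si](CC)(CC)CC)C(C)C | intermediate (not isolated)
10 | (5S)-3-methylidene-5-[(5R)-2-methyl-5-(propan-2-yl)-5-(triethylsilyloxy)cyclopent-1-en-1-yl]oxolan-2-one | C=C1C[C@H](OC1=O)C2=C(C)CC[C@@]2(O[Si](CC)(CC)CC)C(C)C | intermediate
11 | (5S)-3-methyl-5-[(5R)-2-methyl-5-(propan-2-yl)-5-(triethylsilyloxy)cyclopent-1-en-1-yl]oxolan-2-one (C3 epimers) | CC1C[C@H](OC1=O)C2=C(C)CC[C@@]2(O[Si](CC)(CC)CC)C(C)C | intermediate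
12 | (5S)-3-methyl-2-methylidene-5-[(5R)-2-methyl-5-(propan-2-yl)-5-(triethylsilyloxy)cyclopent-1-en-1-yl]oxolane (C3 epimers) | C=C1O[C@H](C2=C(C)CC[C@@]2(O[Si](CC)(CC)CC)C(C)C)CC1C | intermediate
13 | (1R,4R)-4-(triethylsilyloxy)dauc-5-en-9-one (C8 epimers) | CC1CC=C2[C@](O[Si](CC)(CC)CC)(C(C)C)CC[C@]2(C)CC1=O | intermediate
14 | bromomagnesium C8–C9 enolate of 13 | CC1=C(O[Mg]Br)C[C@@]2(C)CC[C@@](O[Si](CC)(CC)CC)(C(C)C)C2=CC1 | intermediate (not isolated)
15 | (1R,4R)-4-(triethylsilyloxy)dauca-5,8-dien-9-yl trifluoromethanesulfonate | CC1=C(OS(=O)(=O)C(F)(F)F)C[C@@]2(C)CC[C@@](O[Si](CC)(CC)CC)(C(C)C)C2=CC1 | intermediate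
16 | 6α-boranyl-5α-H adduct of 15, 6-boranyl-4-(triethylsilyloxy)dauc-8-en-9-yl trifluoromethanesulfonate | CC1=C(OS(=O)(=O)C(F)(F)F)C[C@@]2(C)CC[C@@](O[Si](CC)(CC)CC)(C(C)C)[C@@H]2[C@@H](B)C1 | intermediate (not isolated)
17 | (1R,4R,5S,6S)-6-hydroxy-4-(triethylsilyloxy)dauc-8-en-9-yl trifluoromethanesulfonate | CC1=C(OS(=O)(=O)C(F)(F)F)C[C@@]2(C)CC[C@@](O[Si](CC)(CC)CC)(C(C)C)[C@@H]2[C@@H](O)C1 | intermediate
18 | (1R,4R,5S,6S)-4-(triethylsilyloxy)dauc-8-en-6-ol | CC1=CC[C@@]2(C)CC[C@@](O[Si](CC)(CC)CC)(C(C)C)[C@@H]2[C@@H](O)C1 | intermediate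
19 | (E)-p-coumaric acid, (2E)-3-(4-hydroxyphenyl)prop-2-enoic acid | O=C(O)/C=C/c1ccc(O)cc1 | starting material
20 | tert-butyldimethylsilyl (2E)-3-[4-(tert-butyldimethylsilyloxy)phenyl]prop-2-enoate | CC(C)(C)[Si](C)(C)OC(=O)/C=C/c1ccc(O[Si](C)(C)C(C)(C)C)cc1 | intermediate (not isolated)
21 | (2E)-3-[4-(tert-butyldimethylsilyloxy)phenyl]prop-2-enoic acid | O=C(O)/C=C/c1ccc(O[Si](C)(C)C(C)(C)C)cc1 | intermediate
22 | (1R,4R,5S,6S)-4-(triethylsilyloxy)dauc-8-en-6-yl (2E)-3-[4-(tert-butyldimethylsilyloxy)phenyl]prop-2-enoate | CC1=CC[C@@]2(C)CC[C@@](O[Si](CC)(CC)CC)(C(C)C)[C@@H]2[C@@H](OC(=O)/C=C/c2ccc(O[Si](C)(C)C(C)(C)C)cc2)C1 | intermediate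
23 | (1R,4R,5S,6S)-4-hydroxydauc-8-en-6-yl (2E)-3-(4-hydroxyphenyl)prop-2-enoate | CC1=CC[C@@]2(C)CC[C@@](O)(C(C)C)[C@@H]2[C@@H](OC(=O)/C=C/c2ccc(O)cc2)C1 | target

**Step count**
Total: 13 steps. Longest linear sequence: 12 steps (steps 1–10, 12 and 13 from compound 1); step 11 is a one-step side branch.

**Steps most likely to fail**

Step 7 (Claisen ring expansion). The bond has to form at a tetrasubstituted alkene carbon at about 180 °C. At that temperature the exocyclic enol ether double bond may migrate into the oxolane ring (a hydrogen at C8 is available), which destroys the allyl vinyl ether. The doubly substituted allylic C6–O bond may also ionise, which would lose the stereochemical relay. The fallback keeps the same disconnection but raises the oxidation level at C8. It sets out from α-methylene lactone 10 and omits the hydrogenation. Methylenation with Cp2TiMe2 would give (5S)-2,3-dimethylidene-5-[(5R)-2-methyl-5-(propan-2-yl)-5-(triethylsilyloxy)cyclopent-1-en-1-yl]oxolane F1, which has no hydrogen at C8 and cannot isomerise in this way. Its Claisen rearrangement at high dilution (to suppress diene dimerisation) would give the exocyclic enone (1R,4R)-4-(triethylsilyloxy)dauca-5,8(14)-dien-9-one F2. Conjugate reduction with LiBH(s-Bu)3 at −78 °C would form the lithium C8–C9 enolate F3 regiospecifically, and trapping with PhNTf2 returns to the route at enol triflate 15, so step 8 is bypassed as well.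

Step 9 (hydroboration–oxidation). Facial discrimination may be insufficient: the isopropyl group on the α face of C4 could offset the shielding of the β face by the angular methyl and the silyloxy group, so that borane adds partly from the β face and gives the cis-fused isomer. Slow addition to the hindered alkene would also lengthen exposure of the triflate to the oxidant. The fallback replaces substrate control by reagent control. Starting from 15, monoisopinocampheylborane IpcBH2 (the antipode matched with α-face delivery; both are available from the two α-pinenes) would give the alkyl(isopinocampheyl)borane F4, in which the chiral borane decides the face at the trisubstituted alkene. Oxidation with NaBO3·4H2O then returns to the route at alcohol 17.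

Step 4 (asymmetric allylation/lactonisation). Addition to the neopentyl-type tetrasubstituted enal may be slow, and the C4 stereocentre may oppose the catalyst, eroding facial selectivity at C6 and, through the relay, at C1. The fallback separates C–C bond formation from stereocontrol. Starting from 6 and 7, a Barbier allylation with Zn dust in THF–aqueous NH4Cl would give ethyl 4-hydroxy-2-methylidene-4-[(5R)-2-methyl-5-(propan-2-yl)-5-(triethylsilyloxy)cyclopent-1-en-1-yl]butanoate as a C4 epimer mixture F5. Oxidation with Dess–Martin periodinane (NaHCO3 buffer) would give ethyl 2-methylidene-4-oxo-4-[(5R)-2-methyl-5-(propan-2-yl)-5-(triethylsilyloxy)cyclopent-1-en-1-yl]butanoate F6. Corey–Bakshi–Shibata reduction with the (R)-Me-CBS oxazaborolidine and BH3·SMe2, the cyclopentenyl group acting as the large substituent, should give the (S)-carbinol 9. Catalytic NaH in THF then closes it to lactone 10, where the route is rejoined.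

**Further compounds**
F1 | step 7 | (5S)-2,3-dimethylidene-5-[(5R)-2-methyl-5-(propan-2-yl)-5-(triethylsilyloxy)cyclopent-1-en-1-yl]oxolane | C=C1O[C@H](C2=C(C)CC[C@@]2(O[Si](CC)(CC)CC)C(C)C)CC1=C
F2 | step 7 | (1R,4R)-4-(triethylsilyloxy)dauca-5,8(14)-dien-9-one | C=C1CC=C2[C@](O[Si](CC)(CC)CC)(C(C)C)CC[C@]2(C)CC1=O
F3 | step 7 | lithium C8–C9 enolate, lithium (1R,4R)-4-(triethylsilyloxy)dauca-5,8-dien-9-olate | CC1=C(O[Li])C[C@@]2(C)CC[C@@](O[Si](CC)(CC)CC)(C(C)C)C2=CC1
F4 | step 9 | 6α-[(isopinocampheyl)boranyl] adduct of 15 (isopinocampheyl group drawn as derived from (+)-α-pinene) | C[C@H]1[C@H](B[C@H]3CC(C)=C(OS(=O)(=O)C(F)(F)F)C[C@@]4(C)CC[C@@](O[Si](CC)(CC)CC)(C(C)C)[C@H]34)C[C@@H]2C[C@H]1C2(C)C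
F5 | step 4 | ethyl 4-hydroxy-2-methylidene-4-[(5R)-2-methyl-5-(propan-2-yl)-5-(triethylsilyloxy)cyclopent-1-en-1-yl]butanoate (C4 epimers) | CCOC(=O)C(=C)CC(O)C1=C(C)CC[C@@]1(O[Si](CC)(CC)CC)C(C)C
F6 | step 4 | ethyl 2-methylidene-4-oxo-4-[(5R)-2-methyl-5-(propan-2-yl)-5-(triethylsilyloxy)cyclopent-1-en-1-yl]butanoate | CCOC(=O)C(=C)CC(=O)C1=C(C)CC[C@@]1(O[Si](CC)(CC)CC)C(C)C
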